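**Retrosynthetic overview**
1. The exocyclic (E)-alkene is cut by an aldol condensation between an (S)-γ-lactone and a C17 aldehyde that already carries the butenolide.
2. The C2–C3 bond and the (4E)-alkene of that aldehyde come from an Eschenmoser–Claisen [3,3] rearrangement of a 2-methylallylic alcohol; the amide is then reduced to the aldehyde.
3. The allylic alcohol comes from the terminal epoxide of (E)-geranylacetone, whose methyl ketone is converted into the butenolide (α-hydroxylation, then ketenylidene Wittig ring closure).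
4. The lactone comes from (S)-5-(hydroxymethyl)dihydrofuran-2(3H)-one (L-glutamic acid series) by oxidation and isopropylidene Wittig olefination.
5. Ring order: the γ-lactone ring is bought intact; the butenolide is the only ring built, and it is closed before the rearrangement.

Assumption: commercial (E)-geranylacetone (≥97% E) is used; the epoxide/carbinol stereocentre in the chain intermediates is racemic and is erased by the rearrangement.

**Step 1**
Reactants: 1 (E)-geranylacetone
Product: 3 (E)-8-(3,3-dimethyloxiran-2-yl)-6-methyloct-5-en-2-one (racemic epoxide), via bromohydrin 2 (not isolated)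
Conditions: NBS (1.1 equiv), THF/H2O, 0 °C; then K2CO3, MeOH, rt, same flask
Reagents that add atoms: water, O
Why: Bromonium formation in aqueous THF is selective for the terminal trisubstituted alkene (van Tamelen bromohydrin reaction), water opens it at the tertiary carbon, and K2CO3 closes the bromohydrin to the epoxide by intramolecular Williamson etherification, the new centre being racemic and erased in step 5.

**Step 2**
Reactants: 3 (E)-8-(3,3-dimethyloxiran-2-yl)-6-methyloct-5-en-2-one
Product: 5 (E)-8-(3,3-dimethyloxiran-2-yl)-1-hydroxy-6-methyloct-5-en-2-one, via potassium enolate 4 (not isolated)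
Conditions: KN(SiMe3)2 (1.1 equiv), THF, −78 °C (ketone added to base); racemic 2-(phenylsulfonyl)-3-phenyloxaziridine, −78 °C; AcOH quench
Reagents that add atoms: 2-(phenylsulfonyl)-3-phenyloxaziridine, O=S(=O)(N1OC1c1ccccc1)c1ccccc1
Why: The bulky amide base removes a methyl proton under kinetic control and the N-sulfonyloxaziridine transfers electrophilic oxygen to the enolate carbon (Davis enolate hydroxylation) without touching the epoxide or alkene, and no stereocentre is formed.

**Step 3**
Reactants: 5 (E)-8-(3,3-dimethyloxiran-2-yl)-1-hydroxy-6-methyloct-5-en-2-one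
Product: 7 4-[(E)-6-(3,3-dimethyloxiran-2-yl)-4-methylhex-3-en-1-yl]furan-2(5H)-one, via ester ylide 6 (not isolated)
Conditions: Ph3P=C=C=O (1.2 equiv), toluene, 100 °C
Reagents that add atoms: (triphenylphosphoranylidene)ketene, O=C=C=P(c1ccccc1)(c1ccccc1)c1ccccc1
Why: The primary alcohol adds to the ketene ylide to give an ester-stabilised phosphorane that closes onto the ketone by intramolecular Wittig olefination (Bestmann butenolide synthesis), placing the side chain at C4 of the butenolide.

**Step 4**
Reactants: 7 4-[(E)-6-(3,3-dimethyloxiran-2-yl)-4-methylhex-3-en-1-yl]furan-2(5H)-one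
Product: 8 4-[(E)-7-hydroxy-4,8-dimethylnona-3,8-dien-1-yl]furan-2(5H)-one (racemic)
Conditions: Al(OiPr)3 (2 equiv), toluene, 110 °C; 1 M HCl work-up
Reagents that add atoms: none
Why: The Lewis acidic aluminium alkoxide opens the trisubstituted epoxide at the tertiary carbon with syn removal of a methyl proton (epoxide to allylic alcohol isomerisation), giving the 2-methylallylic secondary alcohol as a racemate whose centre is erased in step 5.

**Step 5 (key step)**
Reactants: 8 4-[(E)-7-hydroxy-4,8-dimethylnona-3,8-dien-1-yl]furan-2(5H)-one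
Product: 10 (4E,8E)-N,N,4,8-tetramethyl-11-(5-oxo-2,5-dihydrofuran-3-yl)undeca-4,8-dienamide, via ketene N,O-acetal 9 (not isolated)
Conditions: MeC(OMe)2NMe2 (4 equiv), xylene, 140 °C, MeOH distilled off
Reagents that add atoms: N,N-dimethylacetamide dimethyl acetal, CC(OC)(OC)N(C)C
Why: Alcohol exchange and loss of methanol give the ketene N,O-acetal, which undergoes the [3,3]-sigmatropic Eschenmoser–Claisen rearrangement through a chair transition state with the carbinol substituent equatorial (an axial chain would clash with NMe2), forming the C2–C3 bond and the (4E)-trisubstituted alkene with an expected selectivity above 95:5.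

**Step 6**
Reactants: 10 (4E,8E)-N,N,4,8-tetramethyl-11-(5-oxo-2,5-dihydrofuran-3-yl)undeca-4,8-dienamide
Product: 12 (4E,8E)-4,8-dimethyl-11-(5-oxo-2,5-dihydrofuran-3-yl)undeca-4,8-dienal, via zirconium hemiaminal 11 (not isolated)
Conditions: Cp2Zr(H)Cl (1.6 equiv), THF, rt, 20 min; H2O/SiO2
Reagents that add atoms: none
Why: Hydrozirconation of the tertiary amide carbonyl gives a zirconium hemiaminal that collapses to the aldehyde on hydrolysis (chemoselective amide to aldehyde reduction), and the butenolide and trisubstituted alkenes should not react in this short time.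

**Step 7**
Reactants: 13 (S)-5-(hydroxymethyl)dihydrofuran-2(3H)-one
Product: 14 (S)-5-oxotetrahydrofuran-2-carbaldehyde
Conditions: Dess–Martin periodinane (1.2 equiv), CH2Cl2, 0 °C to rt; filtered and used crude at once
Reagents that add atoms: none
Why: Dess–Martin oxidation gives the aldehyde under non-basic conditions, so the adjacent (S) stereocentre bought with the L-glutamic acid derived lactone is retained.

**Step 8**
Reactants: 14 (S)-5-oxotetrahydrofuran-2-carbaldehyde
Product: 15 (S)-5-(2-methylprop-1-en-1-yl)dihydrofuran-2(3H)-one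
Conditions: i-PrPPh3I (1.15 equiv), n-BuLi (1.1 equiv), THF, 0 °C; then 14, −78 to 0 °C
Reagents that add atoms: isopropyltriphenylphosphonium iodide, CC(C)[P+](c1ccccc1)(c1ccccc1)c1ccccc1.[I-]
Why: Wittig olefination with the non-stabilised isopropylidene ylide at low temperature converts the aldehyde faster than it epimerises or the lactone is attacked, no alkene geometry arises, and the (S) centre is carried through unchanged.

**Step 9**
Reactants: 15 (S)-5-(2-methylprop-1-en-1-yl)dihydrofuran-2(3H)-one; 12 (4E,8E)-4,8-dimethyl-11-(5-oxo-2,5-dihydrofuran-3-yl)undeca-4,8-dienal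
Product: 19 (3E,5S)-3-[(4E,8E)-4,8-dimethyl-11-(5-oxo-2,5-dihydrofuran-3-yl)undeca-4,8-dien-1-ylidene]-5-(2-methylprop-1-en-1-yl)dihydrofuran-2(3H)-one (target), via lithium enolate 16 (not isolated), via lithium aldolate 17 (not isolated), via mesylate 18 (not isolated)
Conditions: LiN(SiMe3)2 (1.15 equiv), 15 (1.2 equiv), THF, −78 °C; 12, −78 °C, 15 min; MsCl, −78 to 0 °C; DBU, 0 °C to rt
Reagents that add atoms: none
Why: Aldol addition of the lactone enolate to the aldehyde, mesylation of the aldolate and DBU-induced E1cB elimination (aldol condensation) give the thermodynamically preferred (E)-alkylidene lactone with the chain anti to the carbonyl, the uncontrolled centres of 17 and 18 vanish, C5 is not acidic and stays (S), and any minor Z isomer is removed by chromatography.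

**Compound list**
1 | (E)-geranylacetone, (5E)-6,10-dimethylundeca-5,9-dien-2-one | CC(C)=CCC/C(C)=C/CCC(C)=O | starting material
2 | (E)-9-bromo-10-hydroxy-6,10-dimethylundec-5-en-2-one (racemic) | CC(C)(O)C(Br)CC/C(C)=C/CCC(C)=O | intermediate
3 | (E)-8-(3,3-dimethyloxiran-2-yl)-6-methyloct-5-en-2-one (racemic) | CC1(C)OC1CC/C(C)=C/CCC(C)=O | intermediate
4 | potassium (E)-8-(3,3-dimethyloxiran-2-yl)-6-methylocta-1,5-dien-2-olate | CC1(C)OC1CC/C(C)=C/CCC(=C)[O-].[K+] | intermediate
5 | (E)-8-(3,3-dimethyloxiran-2-yl)-1-hydroxy-6-methyloct-5-en-2-one (racemic) | CC1(C)OC1CC/C(C)=C/CCC(=O)CO | intermediate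
6 | (E)-8-(3,3-dimethyloxiran-2-yl)-6-methyl-2-oxooct-5-en-1-yl (triphenylphosphoranylidene)acetate | CC1(C)OC1CC/C(C)=C/CCC(=O)COC(=O)C=P(c2ccccc2)(c2ccccc2)c2ccccc2 | intermediate
7 | 4-[(E)-6-(3,3-dimethyloxiran-2-yl)-4-methylhex-3-en-1-yl]furan-2(5H)-one (racemic) | CC1(C)OC1CC/C(C)=C/CCC2=CC(=O)OC2 | intermediate
8 | 4-[(E)-7-hydroxy-4,8-dimethylnona-3,8-dien-1-yl]furan-2(5H)-one (racemic) | C=C(C)C(O)CC/C(C)=C/CCC1=CC(=O)OC1 | intermediate
9 | 4-[(E)-7-{[1-(dimethylamino)vinyl]oxy}-4,8-dimethylnona-3,8-dien-1-yl]furan-2(5H)-one | C=C(C)C(OC(=C)N(C)C)CC/C(C)=C/CCC1=CC(=O)OC1 | intermediate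
10 | (4E,8E)-N,N,4,8-tetramethyl-11-(5-oxo-2,5-dihydrofuran-3-yl)undeca-4,8-dienamide | CN(C)C(=O)CC/C(C)=C/CC/C(C)=C/CCC1=CC(=O)OC1 | intermediate
11 | Cp2Zr(Cl) alkoxide of the N,N-dimethyl hemiaminal of 12 | CN(C)C(O[Zr](Cl)(C1C=CC=C1)C1C=CC=C1)CC/C(C)=C/CC/C(C)=C/CCC1=CC(=O)OC1 | intermediate
12 | (4E,8E)-4,8-dimethyl-11-(5-oxo-2,5-dihydrofuran-3-yl)undeca-4,8-dienal | O=CCC/C(C)=C/CC/C(C)=C/CCC1=CC(=O)OC1 | intermediate
13 | (S)-5-(hydroxymethyl)dihydrofuran-2(3H)-one | OC[C@@H]1CCC(=O)O1 | starting material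
14 | (S)-5-oxotetrahydrofuran-2-carbaldehyde | O=C[C@@H]1CCC(=O)O1 | intermediate
15 | (S)-5-(2-methylprop-1-en-1-yl)dihydrofuran-2(3H)-one | CC(C)=C[C@@H]1CCC(=O)O1 | intermediate
16 | lithium (S)-5-(2-methylprop-1-en-1-yl)-4,5-dihydrofuran-2-olate | CC(C)=C[C@@H]1CC=C([O-])O1.[Li+] | intermediate
17 | lithium alkoxide of (5S)-3-[(4E,8E)-1-hydroxy-4,8-dimethyl-11-(5-oxo-2,5-dihydrofuran-3-yl)undeca-4,8-dien-1-yl]-5-(2-methylprop-1-en-1-yl)dihydrofuran-2(3H)-one (diastereomer mixture) | CC(C)=C[C@@H]1CC(C([O-])CC/C(C)=C/CC/C(C)=C/CCC2=CC(=O)OC2)C(=O)O1.[Li+] | intermediate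
18 | methanesulfonate of the alcohol corresponding to 17 (diastereomer mixture) | CC(C)=C[C@@H]1CC(C(OS(C)(=O)=O)CC/C(C)=C/CC/C(C)=C/CCC2=CC(=O)OC2)C(=O)O1 | intermediate
19 | (3E,5S)-3-[(4E,8E)-4,8-dimethyl-11-(5-oxo-2,5-dihydrofuran-3-yl)undeca-4,8-dien-1-ylidene]-5-(2-methylprop-1-en-1-yl)dihydrofuran-2(3H)-one | CC(C)=C[C@@H]1C/C(=C\CC/C(C)=C/CC/C(C)=C/CCC2=CC(=O)OC2)C(=O)O1 | target

**Step count and risks**
Total steps: 9. Longest linear sequence: 7 (steps 1–6, then 9); steps 7–8 make the lactone partner.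

Most likely to fail, step 9: the lithium enolate may deprotonate or add to the butenolide of 12 before or after the aldol. The fallback sets out from 15 and makes the union a neutral Wittig reaction. Convert 15 (LiN(SiMe3)2, Me3SiCl, THF, −78 °C) into the trimethylsilyl ketene acetal F5 and brominate it with NBS at −78 °C to the α-bromo lactone F6. Heat F6 with PPh3 to the phosphonium bromide F7 and deprotonate with aqueous Na2CO3 to the stabilised ylide F8. Heating F8 with 12 in toluene at 80 °C comes back to the route at 19, with the E geometry expected for a stabilised ylide.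

Step 4: Al(OiPr)3 at 110 °C may open or degrade the butenolide, or give carbonyl rearrangement products. The fallback sets out from 7. Cleave the epoxide with HIO4·2H2O in THF/Et2O to the aldehyde (E)-4-methyl-7-(5-oxo-2,5-dihydrofuran-3-yl)hept-4-enal F4. Add 2-bromopropene under Nozaki–Hiyama–Kishi conditions (CrCl2, catalytic NiCl2, DMF), which tolerate the butenolide, and come back to the route at 8.

Step 2: enolate oxidation may give regioisomers, self-aldol or imine adducts. The fallback sets out from 3 and uses halogenation instead. Trap the kinetic enolate (LiN(iPr)2, Me3SiCl, THF, −78 °C) as the trimethylsilyl enol ether F1 and brominate it with NBS at −78 °C to the bromomethyl ketone F2. Displace bromide with potassium diethylphosphonoacetate in DMF to give the keto phosphonoacetate F3. Close the ring by intramolecular Horner–Wadsworth–Emmons olefination (LiBr, Et3N, MeCN) and come back to the route at 7, bypassing 5.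

**Further compounds**
F1 | step 2 | (E)-{[8-(3,3-dimethyloxiran-2-yl)-6-methylocta-1,5-dien-2-yl]oxy}trimethylsilane | CC1(C)OC1CC/C(C)=C/CCC(=C)O[Si](C)(C)C
F2 | step 2 | (E)-1-bromo-8-(3,3-dimethyloxiran-2-yl)-6-methyloct-5-en-2-one | CC1(C)OC1CC/C(C)=C/CCC(=O)CBr
F3 | step 2 | (E)-8-(3,3-dimethyloxiran-2-yl)-6-methyl-2-oxooct-5-en-1-yl (diethoxyphosphoryl)acetate | CC1(C)OC1CC/C(C)=C/CCC(=O)COC(=O)CP(=O)(OCC)OCC
F4 | step 4 | (E)-4-methyl-7-(5-oxo-2,5-dihydrofuran-3-yl)hept-4-enal | O=CCC/C(C)=C/CCC1=CC(=O)OC1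
F5 | step 9 | (S)-trimethyl{[5-(2-methylprop-1-en-1-yl)-4,5-dihydrofuran-2-yl]oxy}silane | CC(C)=C[C@@H]1CC=C(O[Si](C)(C)C)O1
F6 | step 9 | (5S)-3-bromo-5-(2-methylprop-1-en-1-yl)dihydrofuran-2(3H)-one | CC(C)=C[C@@H]1CC(Br)C(=O)O1
F7 | step 9 | [(5S)-5-(2-methylprop-1-en-1-yl)-2-oxotetrahydrofuran-3-yl]triphenylphosphonium bromide | CC(C)=C[C@@H]1CC([P+](c2ccccc2)(c2ccccc2)c2ccccc2)C(=O)O1.[Br-]
F8 | step 9 | (S)-5-(2-methylprop-1-en-1-yl)-3-(triphenylphosphoranylidene)dihydrofuran-2(3H)-one | CC(C)=C[C@@H]1CC(=P(c2ccccc2)(c2ccccc2)c2ccccc2)C(=O)O1
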